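**Plan**

- Retrosynthesis: ring C of the flavonol is cut at O1–C2 and C3–OH (oxidative chalcone cyclisation) and at the C2–C3 enone bond (aldol), giving acetophenone 16 and aldehyde 18. The acetyl carbon is then removed from C4a, giving phenol 13.
- Ring A of 13 is cut at C8a–C8, C6–C7 and C4a–C8a into 3-ethoxycyclobutenone 4 and the prenyl methoxyalkyne 8.
- Enabling feature: ring A carries oxygen on C5, C7 and C8a in a 1,3,5 pattern, with the prenyl group on C8 between C7–OMe and C8a–O and hydrogen on C6. A 3-alkoxycyclobutenone and a prenyl-substituted methoxyalkyne deliver this pattern by connectivity, leaving C4a as the only free ortho carbon.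
- Forward order: ring A (step 3), then the C4 acyl carbon (steps 4–6), chalcone (step 8), ring C (step 9); ring B arrives intact from 4-hydroxybenzaldehyde. The C5 ethyl ether keeps O5 distinct from the C8a hydroxyl until ring C is closed and is removed last.
- Stereochemistry: the target has no stereocentre. The stereocentres in 10, 15 and 20 are racemic and are destroyed within the route.

Key step: step 3

Remark: cyclobutenone 4 is assumed to open to its vinylketene at 80–110 °C as other cyclobutenones do.

**Route**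

Step 1
Reactants: 1 ethoxyacetylene; 2 acetone
Product: 4 3-ethoxycyclobut-2-en-1-one, via ketene 3 (not isolated)
Conditions: 2 cracked in a ketene generator (glowing Ni–Cr wire, about 700 °C), gas stream passed into 1 in CH2Cl2, 0 °C → rt; distillation under reduced pressure
Reagents that add atoms: none
Why: Ketene [2+2] cycloaddition to an alkoxyalkyne; the nucleophilic terminal carbon of 1 bonds to the ketene carbonyl carbon, so the vinylogous-ester cyclobutenone is the expected regioisomer.

Step 2
Reactants: 5 chloroacetaldehyde dimethyl acetal; 6 prenyl bromide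
Product: 8 1-methoxy-5-methylhex-4-en-1-yne, via sodium methoxyacetylide 7 (not isolated)
Conditions: NaNH2 (3.1 equiv), liquid NH3, −33 °C; then 6, −33 °C; NH4Cl quench, pentane extraction, distillation
Reagents that add atoms: none
Why: Twofold base-induced elimination (MeOH, then HCl) gives the alkoxyacetylide NaC≡COMe, which is alkylated by the primary allylic bromide in an SN2 reaction, the standard one-pot preparation of 1-alkoxy-1-alkynes.

Step 3
Reactants: 4 3-ethoxycyclobut-2-en-1-one; 8 1-methoxy-5-methylhex-4-en-1-yne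
Product: 13 5-ethoxy-3-methoxy-2-(3-methylbut-2-en-1-yl)phenol, via vinylketene 9 (not isolated), via 4-(1-ethoxyethenyl)cyclobutenone 10 (not isolated), via dienylketene 11 (not isolated), via cyclohexa-2,4-dienone 12 (not isolated)
Conditions: 8 (1.5 equiv), toluene, 80 °C then 110 °C, sealed tube under argon; then K2CO3, MeOH, rt (frees any O-acylated phenol)
Reagents that add atoms: none
Why: Thermal 4π-electrocyclic opening of 4 gives vinylketene 9, whose ketene C=C adds to the ynol ether in a regioselective [2+2] cycloaddition to cyclobutenone 10; reversible 4π opening of 10 gives dienylketene 11, which closes to 12 and tautomerises to 13. This is the Danheiser benzannulation of a cyclobutenone with an alkoxyalkyne. Ring A is closed by a thermal disrotatory 6π electrocyclisation of 11 that forms C4a–C8a, after the [2+2] step has made C8a–C8 and C6–C7. No stereocentre survives, since the sp3 carbon of 10 is lost on ring opening and 13 is aromatic. The step needs a single alkyne orientation, which polarity secures: the prenyl-bearing carbon of 8 is the nucleophilic β-carbon of the ynol ether and bonds to the electrophilic ketene carbonyl carbon (future C8a), so prenyl ends ortho and OMe meta to the new phenol oxygen; only the isomer of 11 with ketene and ethoxyvinyl cis can close, and the reversible opening of 10 feeds that isomer. A methyl ynol ether is chosen because it has no β-hydrogen for the retro-ene alkene loss that ethyl and tert-butyl ynol ethers undergo on heating.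

Step 4
Reactants: 13 5-ethoxy-3-methoxy-2-(3-methylbut-2-en-1-yl)phenol
Product: 14 6-ethoxy-2-hydroxy-4-methoxy-3-(3-methylbut-2-en-1-yl)benzaldehyde
Conditions: MgCl2 (anhydrous), Et3N, paraformaldehyde, MeCN, reflux; then cold 1 M HCl
Reagents that add atoms: paraformaldehyde (as formaldehyde), C=O
Why: Casnati–Skattebøl ortho-formylation; the phenoxide ArOMgCl delivers formaldehyde to the only free ortho carbon and a second formaldehyde oxidises the benzylic alkoxide by hydride transfer, while the basic medium leaves the ortho-prenylphenol uncyclised.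

Step 5
Reactants: 14 6-ethoxy-2-hydroxy-4-methoxy-3-(3-methylbut-2-en-1-yl)benzaldehyde
Product: 15 racemic 1-[6-ethoxy-2-hydroxy-4-methoxy-3-(3-methylbut-2-en-1-yl)phenyl]ethan-1-ol
Conditions: MeMgBr (3 equiv), THF, −20 → 0 °C; then sat. aq. NH4Cl
Reagents that add atoms: methylmagnesium bromide, C[Mg]Br
Why: Grignard addition to the salicylaldehyde after the first equivalent has deprotonated the phenol; the new carbinol centre is formed without control and is removed in step 6.

Step 6
Reactants: 15 racemic 1-[6-ethoxy-2-hydroxy-4-methoxy-3-(3-methylbut-2-en-1-yl)phenyl]ethan-1-ol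
Product: 16 1-[6-ethoxy-2-hydroxy-4-methoxy-3-(3-methylbut-2-en-1-yl)phenyl]ethan-1-one
Conditions: activated MnO2 (excess), CH2Cl2, rt
Reagents that add atoms: none
Why: Selective MnO2 oxidation of an electron-rich benzylic alcohol to the hydrogen-bonded ortho-hydroxyacetophenone; the trisubstituted alkene is inert and no acid is present to cyclise the prenyl group.

Step 7
Reactants: 17 4-hydroxybenzaldehyde
Product: 18 4-(methoxymethoxy)benzaldehyde
Conditions: MOMCl, i-Pr2NEt, CH2Cl2, 0 °C → rt
Reagents that add atoms: chloromethyl methyl ether, COCCl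
Why: O-Alkylation of the phenol as its MOM ether; a free 4-phenoxide would deactivate the aldehyde in step 8 and the enone in step 9.

Step 8
Reactants: 16 1-[6-ethoxy-2-hydroxy-4-methoxy-3-(3-methylbut-2-en-1-yl)phenyl]ethan-1-one; 18 4-(methoxymethoxy)benzaldehyde
Product: 19 (E)-1-[6-ethoxy-2-hydroxy-4-methoxy-3-(3-methylbut-2-en-1-yl)phenyl]-3-[4-(methoxymethoxy)phenyl]prop-2-en-1-one
Conditions: KOH (50% aq.), EtOH, rt; then AcOH to pH 6 at 0 °C
Reagents that add atoms: none
Why: Claisen–Schmidt condensation of the methyl ketone enolate with a non-enolisable aldehyde; E1cB dehydration gives the thermodynamically preferred (E)-enone.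

Step 9
Reactants: 19 (E)-1-[6-ethoxy-2-hydroxy-4-methoxy-3-(3-methylbut-2-en-1-yl)phenyl]-3-[4-(methoxymethoxy)phenyl]prop-2-en-1-one
Product: 21 5-ethoxy-3-hydroxy-7-methoxy-2-[4-(methoxymethoxy)phenyl]-8-(3-methylbut-2-en-1-yl)-4H-chromen-4-one, via trans-dihydroflavonol 20 (not isolated)
Conditions: 30% H2O2, 2 M NaOH, MeOH–THF, 0 °C → rt; then AcOH
Reagents that add atoms: hydrogen peroxide, OO
Why: Algar–Flynn–Oyamada reaction; alkaline peroxide converts the 2′-hydroxychalcone into the 3-hydroxyflavanone and dehydrogenates it to the flavonol, the electron-releasing 4-OMOM group favouring closure at the benzylic carbon, while nucleophilic peroxide leaves the electron-rich prenyl alkene alone.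

Step 10
Reactants: 21 5-ethoxy-3-hydroxy-7-methoxy-2-[4-(methoxymethoxy)phenyl]-8-(3-methylbut-2-en-1-yl)-4H-chromen-4-one
Product: 22 5-ethoxy-3-hydroxy-2-(4-hydroxyphenyl)-7-methoxy-8-(3-methylbut-2-en-1-yl)-4H-chromen-4-one
Conditions: 3 M HCl, MeOH, 45 °C
Reagents that add atoms: none
Why: Acid-catalysed acetal exchange removes the MOM ether; the prenyl group sits between C7–OMe and the ring oxygen, so no free ortho hydroxyl can add to it.

Step 11
Reactants: 22 5-ethoxy-3-hydroxy-2-(4-hydroxyphenyl)-7-methoxy-8-(3-methylbut-2-en-1-yl)-4H-chromen-4-one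
Product: 23 isoanhydroicaritin, 3,5-dihydroxy-2-(4-hydroxyphenyl)-7-methoxy-8-(3-methylbut-2-en-1-yl)-4H-chromen-4-one
Conditions: MgI2·OEt2 (excess), THF–toluene, 80 °C; then sat. aq. NH4Cl
Reagents that add atoms: none
Why: Chelation-assisted ether cleavage; magnesium bridges the C4 carbonyl and the peri C5 ether oxygen and iodide removes the ethyl group by SN2, a mild dealkylation of 5-alkoxyflavonoids that spares prenyl groups and the non-chelated C7 methyl ether.

**Compound list**

1 | ethoxyacetylene | CCOC#C | starting material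
2 | acetone | CC(C)=O | starting material
3 | ketene | C=C=O | intermediate
4 | 3-ethoxycyclobut-2-en-1-one | CCOC1=CC(=O)C1 | intermediate
5 | chloroacetaldehyde dimethyl acetal | COC(CCl)OC | starting material
6 | prenyl bromide (1-bromo-3-methylbut-2-ene) | CC(C)=CCBr | starting material
7 | sodium methoxyacetylide, NaC≡COMe | [Na+].[C-]#COC | intermediate
8 | 1-methoxy-5-methylhex-4-en-1-yne | COC#CCC=C(C)C | intermediate
9 | 3-ethoxybuta-1,3-dien-1-one, the (1-ethoxyvinyl)ketene | CCOC(=C)C=C=O | intermediate
10 | racemic 4-(1-ethoxyethenyl)-3-methoxy-2-(3-methylbut-2-en-1-yl)cyclobut-2-en-1-one | CCOC(=C)C1C(=O)C(CC=C(C)C)=C1OC | intermediate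
11 | (3E)-5-ethoxy-3-methoxy-2-(3-methylbut-2-en-1-yl)hexa-1,3,5-trien-1-one (ketene and ethoxyvinyl cis across C3=C4) | O=C=C(CC=C(C)C)/C(OC)=C\C(OCC)=C | intermediate
12 | 5-ethoxy-3-methoxy-2-(3-methylbut-2-en-1-yl)cyclohexa-2,4-dien-1-one | CCOC1=CC(OC)=C(CC=C(C)C)C(=O)C1 | intermediate
13 | 5-ethoxy-3-methoxy-2-(3-methylbut-2-en-1-yl)phenol | CCOc1cc(O)c(CC=C(C)C)c(OC)c1 | intermediate
14 | 6-ethoxy-2-hydroxy-4-methoxy-3-(3-methylbut-2-en-1-yl)benzaldehyde | CCOc1cc(OC)c(CC=C(C)C)c(O)c1C=O | intermediate
15 | racemic 1-[6-ethoxy-2-hydroxy-4-methoxy-3-(3-methylbut-2-en-1-yl)phenyl]ethan-1-ol | CCOc1cc(OC)c(CC=C(C)C)c(O)c1C(C)O | intermediate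
16 | 1-[6-ethoxy-2-hydroxy-4-methoxy-3-(3-methylbut-2-en-1-yl)phenyl]ethan-1-one | CCOc1cc(OC)c(CC=C(C)C)c(O)c1C(C)=O | intermediate
17 | 4-hydroxybenzaldehyde | O=Cc1ccc(O)cc1 | starting material
18 | 4-(methoxymethoxy)benzaldehyde | COCOc1ccc(C=O)cc1 | intermediate
19 | (E)-1-[6-ethoxy-2-hydroxy-4-methoxy-3-(3-methylbut-2-en-1-yl)phenyl]-3-[4-(methoxymethoxy)phenyl]prop-2-en-1-one | CCOc1cc(OC)c(CC=C(C)C)c(O)c1C(=O)/C=C/c1ccc(OCOC)cc1 | intermediate
20 | racemic trans-(2R*,3R*)-5-ethoxy-3-hydroxy-7-methoxy-2-[4-(methoxymethoxy)phenyl]-8-(3-methylbut-2-en-1-yl)chroman-4-one (one enantiomer drawn) | CCOc1cc(OC)c(CC=C(C)C)c2O[C@H](c3ccc(OCOC)cc3)[C@@H](O)C(=O)c12 | intermediate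
21 | 5-ethoxy-3-hydroxy-7-methoxy-2-[4-(methoxymethoxy)phenyl]-8-(3-methylbut-2-en-1-yl)-4H-chromen-4-one | CCOc1cc(OC)c(CC=C(C)C)c2oc(-c3ccc(OCOC)cc3)c(O)c(=O)c12 | intermediate
22 | 5-ethoxy-3-hydroxy-2-(4-hydroxyphenyl)-7-methoxy-8-(3-methylbut-2-en-1-yl)-4H-chromen-4-one | CCOc1cc(OC)c(CC=C(C)C)c2oc(-c3ccc(O)cc3)c(O)c(=O)c12 | intermediate
23 | isoanhydroicaritin, 3,5-dihydroxy-2-(4-hydroxyphenyl)-7-methoxy-8-(3-methylbut-2-en-1-yl)-4H-chromen-4-one | COc1cc(O)c2c(=O)c(O)c(-c3ccc(O)cc3)oc2c1CC=C(C)C | target

**Step count**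

Total: 11 steps. Longest linear sequence: 9 steps (step 1 or step 2, then steps 3, 4, 5, 6, 8, 9, 10, 11).

**Steps most likely to fail**

Step 3. The electrocyclic opening of the vinylogous-ester cyclobutenone 4 may need temperatures at which the vinylketene oligomerises or acylates the product phenol faster than the ynol ether captures it. The fallback keeps 8 and the same ring-forming events but makes vinylketene 9 at room temperature by 1,4-dehydrochlorination. It sets out from 8 and from commercial ethyl (E)-3-ethoxybut-2-enoate. The ester is saponified (KOH, aqueous EtOH, acidification to pH 4 at 0 °C) to (E)-3-ethoxybut-2-enoic acid F1. Oxalyl chloride with catalytic DMF in CH2Cl2 converts F1 into (E)-3-ethoxybut-2-enoyl chloride F2. Slow addition of F2 to Et3N and 8 in toluene at room temperature, warming to 80 °C and a K2CO3/MeOH work-up should pass through 9, 10, 11 and 12 and come back to the route at phenol 13.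

Step 9. The C6′ ethoxy group twists the carbonyl out of plane, so closure at the α-carbon to a five-membered aurone may compete with six-membered ring formation. The fallback separates epoxidation from cyclisation and closes the ring under acid, where attack at the benzylic carbon is favoured. It sets out from chalcone 19. Capping the 2′-hydroxyl (NaH, MOMCl, THF, 0 °C) gives (E)-1-[6-ethoxy-4-methoxy-2-(methoxymethoxy)-3-(3-methylbut-2-en-1-yl)phenyl]-3-[4-(methoxymethoxy)phenyl]prop-2-en-1-one F3. Weitz–Scheffer epoxidation (H2O2, NaOH, MeOH–THF) gives the racemic trans-epoxide F4. HCl in MeOH at 40 °C removes both MOM groups, and the freed phenol opens the oxirane at the benzylic carbon to give the racemic trans-3,4′-dihydroxyflavanone F5. Brief treatment of F5 with alkaline H2O2 dehydrogenates it to flavonol 22, where the route is rejoined; step 10 is then not needed.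

Step 11. SN2 removal of an ethyl group is slower than that of a methyl group, so forcing the reaction may lead to addition of acid to the prenyl alkene or loss of the C7 methyl ether. The fallback uses the stronger Lewis acid BCl3 on a substrate with no free hydroxyl, so that no HCl is released. It sets out from 22. Ac2O in pyridine gives 5-ethoxy-7-methoxy-8-(3-methylbut-2-en-1-yl)-4-oxo-2-(4-acetoxyphenyl)-4H-chromen-3-yl acetate F6. BCl3 in CH2Cl2 at −78 → −20 °C cleaves the chelated C5 ether to give the 5-hydroxy diacetate F7. K2CO3 in MeOH removes both acetates and returns to target 23.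

**Further compounds**

F1 | step 3 | (E)-3-ethoxybut-2-enoic acid | OC(=O)/C=C(/OCC)C
F2 | step 3 | (E)-3-ethoxybut-2-enoyl chloride | ClC(=O)/C=C(/OCC)C
F3 | step 9 | (E)-1-[6-ethoxy-4-methoxy-2-(methoxymethoxy)-3-(3-methylbut-2-en-1-yl)phenyl]-3-[4-(methoxymethoxy)phenyl]prop-2-en-1-one | CCOc1cc(OC)c(CC=C(C)C)c(OCOC)c1C(=O)/C=C/c1ccc(OCOC)cc1
F4 | step 9 | racemic trans-[6-ethoxy-4-methoxy-2-(methoxymethoxy)-3-(3-methylbut-2-en-1-yl)phenyl]{3-[4-(methoxymethoxy)phenyl]oxiran-2-yl}methanone | CCOc1cc(OC)c(CC=C(C)C)c(OCOC)c1C(=O)[C@@H]1O[C@H]1c1ccc(OCOC)cc1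
F5 | step 9 | racemic trans-(2R*,3R*)-5-ethoxy-3-hydroxy-2-(4-hydroxyphenyl)-7-methoxy-8-(3-methylbut-2-en-1-yl)chroman-4-one | CCOc1cc(OC)c(CC=C(C)C)c2O[C@H](c3ccc(O)cc3)[C@@H](O)C(=O)c12
F6 | step 11 | 2-(4-acetoxyphenyl)-5-ethoxy-7-methoxy-8-(3-methylbut-2-en-1-yl)-4-oxo-4H-chromen-3-yl acetate | CCOc1cc(OC)c(CC=C(C)C)c2oc(-c3ccc(OC(C)=O)cc3)c(OC(C)=O)c(=O)c12
F7 | step 11 | 2-(4-acetoxyphenyl)-5-hydroxy-7-methoxy-8-(3-methylbut-2-en-1-yl)-4-oxo-4H-chromen-3-yl acetate | COc1cc(O)c2c(=O)c(OC(C)=O)c(-c3ccc(OC(C)=O)cc3)oc2c1CC=C(C)C
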